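**Strategy.** Ring A is disconnected at its phenol carbon C3, which lies between the two unsubstituted carbons C2 and C4 and can therefore be supplied last as carbon monoxide. One palladium-catalysed cyclocarbonylation joins CO to both ends of an open C2–C1–C6–C5–C4 dienyl acetate, forming the C2–C3 and C3–C4 bonds and ring A as its aryl acetate in a single operation. The precursor is a (2Z)-2-(acetoxymethyl)penta-2,4-dienoate that already carries the ester (C1), the ring B aroyl group (C6) and the methyl ether (C5). Its Z geometry, with the acetoxymethyl and 1-methoxyvinyl arms cis, is built stereospecifically from (E)-2,3-dibromobut-2-ene-1,4-diol and not left to equilibration.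

Key step: step 11

Remark on numbering and stereochemistry: ring A is numbered C1 (CO2Me), C2 (H), C3 (OH), C4 (H), C5 (OMe), C6 (aroyl). The target has no stereocentre; alcohol 8 is racemic and its centre is removed in step 6. The E/Z letters of 9, 11 and 15–18 change only with CIP priorities: in all of them the CH2O arm stays trans to the aryl carbonyl group.

Remark on the design of 17: its structure is the Z acetate with MOM ethers on ring B. It is made as a single geometric isomer by stereoretentive couplings on an E-dibromide. The ester is introduced after the ketone, so that no hydroxy ester able to lactonize exists. The allylic acetate is installed last, so that it meets zerovalent palladium only in step 11.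

**Route**

Step 1
Reactants: 1 orcinol
Product: 2 4-chloro-5-methylbenzene-1,3-diol
Conditions: SO2Cl2 (1.0 equiv), Et2O, 0 °C to rt
Reagents that add atoms: sulfuryl chloride, O=S(=O)(Cl)Cl
Why: Electrophilic aromatic chlorination of a resorcinol, in which the two equivalent positions ortho to one hydroxyl and para to the other should react in preference to the crowded position between the hydroxyls, one equivalent of reagent at 0 °C limiting dichlorination and crystallization removing the minor 2-chloro isomer.

Step 2
Reactants: 2 4-chloro-5-methylbenzene-1,3-diol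
Product: 3 2-chloro-1,5-bis(methoxymethoxy)-3-methylbenzene
Conditions: NaH, MOMCl, DMF, 0 °C to rt
Reagents that add atoms: chloromethyl methyl ether, COCCl
Why: Double Williamson O-alkylation of the bis-phenoxide (MOM protection), giving ethers that should survive organolithium, palladium and Ac2O/Et3N chemistry, direct the lithiation of step 5 and leave under mild acid at the end.

Step 3
Reactants: 4 (2E)-2,3-dibromobut-2-ene-1,4-diol
Product: 5 (2E)-2,3-dibromo-4-[(tert-butyldimethylsilyl)oxy]but-2-en-1-ol
Conditions: NaH (1.0 equiv), THF, 0 °C; then TBSCl (1.0 equiv), rt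
Reagents that add atoms: tert-butyldimethylsilyl chloride, CC(C)(C)[Si](C)(C)Cl
Why: Statistical monosilylation of a symmetrical diol through its monosodium alkoxide, in which either hydroxyl leads to the same product and the alkene geometry is untouched.

Step 4
Reactants: 5 (2E)-2,3-dibromo-4-[(tert-butyldimethylsilyl)oxy]but-2-en-1-ol
Product: 6 (2E)-2,3-dibromo-4-[(tert-butyldimethylsilyl)oxy]but-2-enal
Conditions: Dess–Martin periodinane, CH2Cl2, 0 °C to rt
Reagents that add atoms: none
Why: Dess–Martin oxidation of the primary allylic alcohol to the enal under neutral conditions that leave the silyl ether, both vinyl bromides and the E geometry intact.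

Step 5
Reactants: 3 2-chloro-1,5-bis(methoxymethoxy)-3-methylbenzene; 6 (2E)-2,3-dibromo-4-[(tert-butyldimethylsilyl)oxy]but-2-enal
Product: 8 (2E)-2,3-dibromo-4-[(tert-butyldimethylsilyl)oxy]-1-[3-chloro-2,6-bis(methoxymethoxy)-4-methylphenyl]but-2-en-1-ol (racemic), via aryllithium 7 (not isolated)
Conditions: 3, n-BuLi, THF, 0 °C; then 6, −78 °C; aq NH4Cl
Reagents that add atoms: none
Why: Directed ortho-metalation at the only ring C–H flanked by two MOM ethers, then 1,2-addition of the aryllithium to the non-enolizable aldehyde at −78 °C, where carbonyl addition should outrun lithium–bromine exchange; the new carbinol centre forms as a racemate and is removed in step 6.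

Step 6
Reactants: 8 (2E)-2,3-dibromo-4-[(tert-butyldimethylsilyl)oxy]-1-[3-chloro-2,6-bis(methoxymethoxy)-4-methylphenyl]but-2-en-1-ol
Product: 9 (2E)-2,3-dibromo-4-[(tert-butyldimethylsilyl)oxy]-1-[3-chloro-2,6-bis(methoxymethoxy)-4-methylphenyl]but-2-en-1-one
Conditions: Dess–Martin periodinane, pyridine, CH2Cl2, 0 °C to rt
Reagents that add atoms: none
Why: Dess–Martin oxidation of the hindered benzylic, allylic alcohol to the aryl ketone, with pyridine buffering the acetic acid so that the MOM and silyl ethers persist.

Step 7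
Reactants: 9 (2E)-2,3-dibromo-4-[(tert-butyldimethylsilyl)oxy]-1-[3-chloro-2,6-bis(methoxymethoxy)-4-methylphenyl]but-2-en-1-one; 10 carbon monoxide
Product: 11 methyl (2E)-3-bromo-2-{[(tert-butyldimethylsilyl)oxy]methyl}-4-[3-chloro-2,6-bis(methoxymethoxy)-4-methylphenyl]-4-oxobut-2-enoate
Conditions: Pd(OAc)2 (5 mol %), Xantphos, CO (1 atm), MeOH, Et3N, THF, 40 °C
Reagents that add atoms: methanol, CO
Why: Palladium-catalysed methoxycarbonylation of a vinyl bromide with retention of geometry, oxidative addition selecting the C3–Br bond, which is a vinylogous acyl bromide, over the C2–Br bond next to the twisted aroyl group.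

Step 8
Reactants: 12 methyl vinyl ether
Product: 14 tributyl(1-methoxyethenyl)stannane, via 1-methoxyvinyllithium 13 (not isolated)
Conditions: t-BuLi, THF, −78 to 0 °C; then Bu3SnCl, −78 °C to rt
Reagents that add atoms: tributyltin chloride, CCCC[Sn](Cl)(CCCC)CCCC
Why: Alpha-deprotonation of the vinyl ether by t-BuLi and quench of the vinyllithium with the tin chloride, a standard preparation of 1-alkoxyvinylstannanes.

Step 9
Reactants: 11 methyl (2E)-3-bromo-2-{[(tert-butyldimethylsilyl)oxy]methyl}-4-[3-chloro-2,6-bis(methoxymethoxy)-4-methylphenyl]-4-oxobut-2-enoate; 14 tributyl(1-methoxyethenyl)stannane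
Product: 15 methyl (2Z)-2-{[(tert-butyldimethylsilyl)oxy]methyl}-3-[3-chloro-2,6-bis(methoxymethoxy)-4-methylbenzoyl]-4-methoxypenta-2,4-dienoate
Conditions: Pd2(dba)3 (5 mol %), AsPh3, CuI, DMF, 50 °C; Et3N-deactivated silica
Reagents that add atoms: none
Why: Stille coupling at the beta-bromoacrylate carbon with retention of alkene geometry, AsPh3 and CuI accelerating transmetalation at the hindered centre, so that the 1-methoxyvinyl group ends cis to the silyloxymethyl arm.

Step 10
Reactants: 15 methyl (2Z)-2-{[(tert-butyldimethylsilyl)oxy]methyl}-3-[3-chloro-2,6-bis(methoxymethoxy)-4-methylbenzoyl]-4-methoxypenta-2,4-dienoate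
Product: 17 methyl (2Z)-2-(acetoxymethyl)-3-[3-chloro-2,6-bis(methoxymethoxy)-4-methylbenzoyl]-4-methoxypenta-2,4-dienoate, via primary alcohol 16 (not isolated)
Conditions: TBAF, AcOH, THF, 0 °C; then Ac2O, pyridine, 0 °C to rt
Reagents that add atoms: acetic anhydride, CC(=O)OC(C)=O
Why: Fluoride desilylation buffered with acetic acid, then base-mediated O-acetylation of the primary alcohol, a sequence that never exposes the enol ether to free acid.

Step 11
Reactants: 17 methyl (2Z)-2-(acetoxymethyl)-3-[3-chloro-2,6-bis(methoxymethoxy)-4-methylbenzoyl]-4-methoxypenta-2,4-dienoate; 10 carbon monoxide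
Product: 20 methyl 5-acetoxy-2-[3-chloro-2,6-bis(methoxymethoxy)-4-methylbenzoyl]-3-methoxybenzoate, via dienylketene 18 (not isolated), via phenol 19 (not isolated)
Conditions: PdCl2(PPh3)2 (5 mol %), CO (60 atm), Ac2O, Et3N, toluene, 140 °C
Reagents that add atoms: acetic anhydride, CC(=O)OC(C)=O
Why: Zerovalent palladium, formed in situ from PdCl2(PPh3)2, ionizes the allylic acetate of 17 to a pi-allyl complex, CO inserts at its unhindered CH2 terminus (C2–C3 bond) and Et3N removes the now acidic C2 proton from the acylpalladium species to give dienylketene 18. Ring A then closes by a thermal disrotatory six-electron electrocyclization that joins the ketene carbon C3 to the terminal CH2 (C4) of the methoxyvinyl arm; enolization of the cyclohexadienone gives phenol 19, which Ac2O caps as acetate 20. The closest known reaction type is the cyclocarbonylation of 2,4-pentadienyl and cinnamyl acetates to phenyl and naphthyl acetates with the same catalyst, CO, Ac2O and Et3N, so 17 belongs to the established substrate class and differs only in its degree of substitution. No stereocentre is created. The selectivity required is closure of the ketene onto C4 and not onto the aroyl oxygen (which would give a 2-pyranone): the Z geometry of 17 places the methoxyvinyl arm cis and the aroyl carbonyl trans to the CH2 that becomes the ketene, and high CO pressure should let insertion outrun syn/anti exchange in the pi-allyl complex. Regiochemistry within ring A is not in question, because C1, C5 and C6 already carry the ester, the methyl ether and the aroyl group before the ring exists.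

Step 12
Reactants: 20 methyl 5-acetoxy-2-[3-chloro-2,6-bis(methoxymethoxy)-4-methylbenzoyl]-3-methoxybenzoate
Product: 21 monochlorosulochrin
Conditions: HCl (3 M in MeOH), 45 °C
Reagents that add atoms: none
Why: Acid-catalysed transesterification of the aryl acetate and acetal exchange of both MOM ethers with methanol, conditions under which the methyl ester, the aryl methyl ether, the aryl chloride and the benzophenone carbonyl are inert.

**Compound list**

1 | orcinol (5-methylbenzene-1,3-diol) | Cc1cc(O)cc(O)c1 | starting material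
2 | 4-chloro-5-methylbenzene-1,3-diol | Cc1cc(O)cc(O)c1Cl | intermediate
3 | 2-chloro-1,5-bis(methoxymethoxy)-3-methylbenzene | COCOc1cc(C)c(Cl)c(OCOC)c1 | intermediate
4 | (2E)-2,3-dibromobut-2-ene-1,4-diol | OC/C(Br)=C(Br)/CO | starting material
5 | (2E)-2,3-dibromo-4-[(tert-butyldimethylsilyl)oxy]but-2-en-1-ol | CC(C)(C)[Si](C)(C)OC/C(Br)=C(Br)/CO | intermediate
6 | (2E)-2,3-dibromo-4-[(tert-butyldimethylsilyl)oxy]but-2-enal | CC(C)(C)[Si](C)(C)OC/C(Br)=C(Br)/C=O | intermediate
7 | [3-chloro-2,6-bis(methoxymethoxy)-4-methylphenyl]lithium | [Li]c1c(OCOC)cc(C)c(Cl)c1OCOC | intermediate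
8 | (2E)-2,3-dibromo-4-[(tert-butyldimethylsilyl)oxy]-1-[3-chloro-2,6-bis(methoxymethoxy)-4-methylphenyl]but-2-en-1-ol (racemic) | CC(C)(C)[Si](C)(C)OC/C(Br)=C(Br)/C(O)c1c(OCOC)cc(C)c(Cl)c1OCOC | intermediate
9 | (2E)-2,3-dibromo-4-[(tert-butyldimethylsilyl)oxy]-1-[3-chloro-2,6-bis(methoxymethoxy)-4-methylphenyl]but-2-en-1-one | CC(C)(C)[Si](C)(C)OC/C(Br)=C(Br)/C(=O)c1c(OCOC)cc(C)c(Cl)c1OCOC | intermediate
10 | carbon monoxide | [C-]#[O+] | starting material
11 | methyl (2E)-3-bromo-2-{[(tert-butyldimethylsilyl)oxy]methyl}-4-[3-chloro-2,6-bis(methoxymethoxy)-4-methylphenyl]-4-oxobut-2-enoate | COC(=O)/C(CO[Si](C)(C)C(C)(C)C)=C(/Br)C(=O)c1c(OCOC)cc(C)c(Cl)c1OCOC | intermediate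
12 | methyl vinyl ether | COC=C | starting material
13 | 1-methoxyvinyllithium | [Li]C(=C)OC | intermediate
14 | tributyl(1-methoxyethenyl)stannane | CCCC[Sn](CCCC)(CCCC)C(=C)OC | intermediate
15 | methyl (2Z)-2-{[(tert-butyldimethylsilyl)oxy]methyl}-3-[3-chloro-2,6-bis(methoxymethoxy)-4-methylbenzoyl]-4-methoxypenta-2,4-dienoate | COC(=O)/C(CO[Si](C)(C)C(C)(C)C)=C(/C(=C)OC)C(=O)c1c(OCOC)cc(C)c(Cl)c1OCOC | intermediate
16 | methyl (2Z)-3-[3-chloro-2,6-bis(methoxymethoxy)-4-methylbenzoyl]-2-(hydroxymethyl)-4-methoxypenta-2,4-dienoate | COC(=O)/C(CO)=C(/C(=C)OC)C(=O)c1c(OCOC)cc(C)c(Cl)c1OCOC | intermediate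
17 | methyl (2Z)-2-(acetoxymethyl)-3-[3-chloro-2,6-bis(methoxymethoxy)-4-methylbenzoyl]-4-methoxypenta-2,4-dienoate | COC(=O)/C(COC(C)=O)=C(/C(=C)OC)C(=O)c1c(OCOC)cc(C)c(Cl)c1OCOC | intermediate
18 | methyl (2Z)-3-[3-chloro-2,6-bis(methoxymethoxy)-4-methylbenzoyl]-4-methoxy-2-(2-oxoethenyl)penta-2,4-dienoate (dienylketene) | COC(=O)/C(C=C=O)=C(/C(=C)OC)C(=O)c1c(OCOC)cc(C)c(Cl)c1OCOC | intermediate
19 | methyl 2-[3-chloro-2,6-bis(methoxymethoxy)-4-methylbenzoyl]-5-hydroxy-3-methoxybenzoate | COC(=O)c1cc(O)cc(OC)c1C(=O)c1c(OCOC)cc(C)c(Cl)c1OCOC | intermediate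
20 | methyl 5-acetoxy-2-[3-chloro-2,6-bis(methoxymethoxy)-4-methylbenzoyl]-3-methoxybenzoate | COC(=O)c1cc(OC(C)=O)cc(OC)c1C(=O)c1c(OCOC)cc(C)c(Cl)c1OCOC | intermediate
21 | monochlorosulochrin, methyl 2-(3-chloro-2,6-dihydroxy-4-methylbenzoyl)-5-hydroxy-3-methoxybenzoate | COC(=O)c1cc(O)cc(OC)c1C(=O)c1c(O)cc(C)c(Cl)c1O | target

**Count and risks**

Total step count: 12. Longest linear sequence: 9 steps (steps 1, 2, 5, 6, 7, 9, 10, 11, 12 from orcinol; equally steps 3, 4, 5, 6, 7, 9, 10, 11, 12 from the dibromodiol).

Steps most likely to fail: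

1. Step 11 (key step).
   - What may go wrong: syn/anti exchange in the pi-allyl complex before CO insertion, after which the ketene closes onto the aroyl oxygen instead of C4; a thermal 1,5-hydrogen shift in the cis-dienyl acetate or hydrolysis of the enol ether before ionization; or slow CO insertion at the crowded allyl terminus.
   - Fallback (sets out from 3, returns at 19): ring A is made by a Diels–Alder benzannulation of known type. Lithiation of 3 as in step 5 and quench with DMF gives 3-chloro-2,6-bis(methoxymethoxy)-4-methylbenzaldehyde F1. Lithiated methyl propiolate (LiHMDS, THF, −78 °C) adds to give racemic methyl 4-[3-chloro-2,6-bis(methoxymethoxy)-4-methylphenyl]-4-hydroxybut-2-ynoate F2, and Dess–Martin oxidation gives methyl 4-[3-chloro-2,6-bis(methoxymethoxy)-4-methylphenyl]-4-oxobut-2-ynoate F3. Cycloaddition of F3 with 1,1-dimethoxy-3-(trimethylsilyloxy)buta-1,3-diene (toluene, 80 °C) should be steered by the ketone, the stronger acceptor, so that the nucleophilic CH2 end of the diene bonds to the ester-bearing alkyne carbon. It gives methyl 2-[3-chloro-2,6-bis(methoxymethoxy)-4-methylbenzoyl]-3,3-dimethoxy-5-(trimethylsilyloxy)cyclohexa-1,4-diene-1-carboxylate F4, which is not isolated. K2CO3 in MeOH eliminates methanol and removes the silyl group to give phenol 19, which the conditions of step 12 convert into 21.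

2. Step 7.
   - What may go wrong: insufficient discrimination between the two vinyl bromides, leading to double carbonylation, or displacement of the activated bromide by methanol in an addition–elimination.
   - Fallback (sets out from 9, returns at 11): the ester carbon is brought in by a reagent-limited coupling instead of by CO. Stille coupling of 9 with 1.0 equiv of tributyl(vinyl)stannane (Pd2(dba)3, AsPh3, CuI, DMF, rt) at the same activated bromide gives (2Z)-2-bromo-3-{[(tert-butyldimethylsilyl)oxy]methyl}-1-[3-chloro-2,6-bis(methoxymethoxy)-4-methylphenyl]penta-2,4-dien-1-one F5. Lemieux–Johnson cleavage of the monosubstituted vinyl group (OsO4 cat., NaIO4, 2,6-lutidine, dioxane–water) gives (2E)-3-bromo-2-{[(tert-butyldimethylsilyl)oxy]methyl}-4-[3-chloro-2,6-bis(methoxymethoxy)-4-methylphenyl]-4-oxobut-2-enal F6. Pinnick oxidation (NaClO2, NaH2PO4, 2-methylbut-2-ene) gives (2E)-3-bromo-2-{[(tert-butyldimethylsilyl)oxy]methyl}-4-[3-chloro-2,6-bis(methoxymethoxy)-4-methylphenyl]-4-oxobut-2-enoic acid F7, and alkylation of its carboxylate (MeI, K2CO3, DMF) returns to 11.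

3. Step 9.
   - What may go wrong: slow transmetalation at the hindered tetrasubstituted vinylpalladium centre, with protodestannylation of 14 or geometric isomerization of the vinylpalladium species competing.
   - Fallback (sets out from 11 and 13, returns at 15): a Negishi coupling replaces the tin-based coupling. Compound 13, made as in step 8, is transmetalated with ZnCl2 to chloro(1-methoxyethenyl)zinc F8, which couples with 11 under Pd(PPh3)4 in THF at rt. The more nucleophilic zinc reagent should transmetalate quickly while tolerating the ketone and the ester.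

**Further compounds**

F1 | step 11 | 3-chloro-2,6-bis(methoxymethoxy)-4-methylbenzaldehyde | O=Cc1c(OCOC)cc(C)c(Cl)c1OCOC
F2 | step 11 | methyl 4-[3-chloro-2,6-bis(methoxymethoxy)-4-methylphenyl]-4-hydroxybut-2-ynoate (racemic) | COC(=O)C#CC(O)c1c(OCOC)cc(C)c(Cl)c1OCOC
F3 | step 11 | methyl 4-[3-chloro-2,6-bis(methoxymethoxy)-4-methylphenyl]-4-oxobut-2-ynoate | COC(=O)C#CC(=O)c1c(OCOC)cc(C)c(Cl)c1OCOC
F4 | step 11 | methyl 2-[3-chloro-2,6-bis(methoxymethoxy)-4-methylbenzoyl]-3,3-dimethoxy-5-(trimethylsilyloxy)cyclohexa-1,4-diene-1-carboxylate | COC(=O)C1=C(C(=O)c2c(OCOC)cc(C)c(Cl)c2OCOC)C(OC)(OC)C=C(O[Si](C)(C)C)C1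
F5 | step 7 | (2Z)-2-bromo-3-{[(tert-butyldimethylsilyl)oxy]methyl}-1-[3-chloro-2,6-bis(methoxymethoxy)-4-methylphenyl]penta-2,4-dien-1-one | CC(C)(C)[Si](C)(C)OC/C(C=C)=C(Br)/C(=O)c1c(OCOC)cc(C)c(Cl)c1OCOC
F6 | step 7 | (2E)-3-bromo-2-{[(tert-butyldimethylsilyl)oxy]methyl}-4-[3-chloro-2,6-bis(methoxymethoxy)-4-methylphenyl]-4-oxobut-2-enal | CC(C)(C)[Si](C)(C)OC/C(C=O)=C(Br)/C(=O)c1c(OCOC)cc(C)c(Cl)c1OCOC
F7 | step 7 | (2E)-3-bromo-2-{[(tert-butyldimethylsilyl)oxy]methyl}-4-[3-chloro-2,6-bis(methoxymethoxy)-4-methylphenyl]-4-oxobut-2-enoic acid | CC(C)(C)[Si](C)(C)OC/C(C(=O)O)=C(Br)/C(=O)c1c(OCOC)cc(C)c(Cl)c1OCOC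
F8 | step 9 | chloro(1-methoxyethenyl)zinc | COC(=C)[Zn]Cl
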